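The noon run read 67.1% target at 8.00 min and 67.8% at 12.0 min, a step close to the scatter of 0.5 percentage points. Its last reading is taken here as a finished flask.

| flask | substrate | reagent | free catalyst | added ligand | temperature | remark | time |
|---|---|---|---|---|---|---|---|
| autumn | 0.43 M | 1.72 M | 47 mM | 87 mM | 48 °C | run made earlier |  |
| noon | 0.72 M | 1.72 M | 47 mM | 87 mM | 64 °C | run made earlier |  |
| midnight | 1.2 M | 1.72 M | 47 mM | 87 mM | 48 °C | run made earlier |  |
| winter | 0.86 M | 1.72 M | 47 mM | 200 mM | 64 °C | run made earlier |  |
| green | 0.40 M | 1.72 M | 47 mM | 87 mM | 70 °C |  | 12 min |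
| blue | 1.2 M | 1.72 M | 25 mM | 87 mM | 70 °C |  | 12 min |
| teal | 0.86 M | 1.72 M | 47 mM | 400 mM | 40 °C |  | 12 min |
| violet | 0.86 M | 1.72 M | 47 mM | 87 mM | 70 °C |  | 12 min |

| run | time / min | target / % | substrate / % |
|---|---|---|---|
| autumn | 8.00 | 55.4 | 43.1 |
| autumn | 15.0 | 69.2 | 30.6 |
| autumn | 25.0 | 72.5 | 26.0 |
| autumn | 30.0 | 73.6 | 24.8 |
| autumn | 40.0 | 73.8 | 25.3 |
| noon | 1.00 | 32.1 | 67.9 |
| noon | 3.00 | 57.0 | 42.3 |
| noon | 6.00 | 65.9 | 32.6 |
| noon | 8.00 | 67.1 | 30.2 |
| noon | 12.0 | 67.8 | 30.5 |
| midnight | 3.00 | 28.5 | 71.1 |
| midnight | 6.00 | 43.0 | 55.2 |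
| midnight | 8.00 | 49.3 | 49.7 |
| midnight | 20.0 | 61.6 | 35.1 |
| midnight | 40.0 | 65.0 | 32.9 |
| winter | 2.50 | 53.0 | 46.1 |
| winter | 5.00 | 61.8 | 35.2 |
| winter | 8.00 | 65.5 | 31.1 |
| winter | 10.0 | 65.6 | 31.9 |
| winter | 12.0 | 66.2 | 31.5 |

(each reading ± 0.5 percentage points)

- the numbers in the tables scatter by 0.5 percentage points (one standard deviation)
- no earlier run changes the charge of free catalyst; that part of a forecast is a guess

1. the flasks put in order of amount of target, in percent of the substrate charged, best first, at 12 min (green / blue / teal / violet)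
2. the amount of target, in percent of the substrate charged of the flask you put first, at 12 min
3. the amount of target, in percent of the substrate charged of the flask you put last, at 12 min

Divide the target fraction by the substrate fraction, then by the molarity of reagent left, counting one reagent used per target. Noon's last reading gives 1.80 /M. At 48 °C, autumn gives 2.08 /M and midnight, from a different charge, gives 2.10 /M. Stepped on in the same ratio to 70 °C, this reading becomes 1.71 /M: the plateau quotient, target over substrate per molar reagent left, which a flask finished at that temperature should show.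

Two chemists argue over teal. The first holds to thermodynamic control: each flask has finished by 12 min, so the quotient ranks them. Violet's balance at 1.71 /M gives 66.3%. Teal, colder, has at least the 48 °C quotient and gets 69.9%, above violet.

The second holds to kinetic control and reads the approach to plateau as an exponential. Autumn gives 0.174 /min and noon 0.612 /min, so teal's temperature gets 0.0925 /min. Noon's time constant, 1.63 min, is shorter than 12 min, and the other flasks are hotter. Teal's is 10.8 min, so teal has not finished. Joining the two ends, my own reckoning for teal covers 67.0% of the approach to 69.9%, which gives 46.9%.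

The forecast takes the second side, “Teal is kinetically limited”, and says green > violet > blue > teal, with 70.5% on top and 44% last, below my 46.9% for teal.

The flasks give green > violet > blue > teal, with green at 68.1% and teal at 47.2%.

    substrate + reagent ⇌ target (K = 1.74 /M, k = 0.410 /M/min, Ea = 68.0 kJ/mol, ΔH = −9.00 kJ/mol)
    substrate + reagent ⇌ isomer of the product (K = 133 /M, k = 0.00695 /M/min, Ea = 76.0 kJ/mol, ΔH = −65.0 kJ/mol)
    target + free catalyst ⇌ isomer of the product + free catalyst, rate k3*[free catalyst]*[target] forward; the back reaction follows from the equilibrium constant (k = 0.0818 /M/min, Ea = 77.0 kJ/mol)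
    2 free catalyst → spent catalyst (k = 4.49 /M/min, Ea = 60.0 kJ/mol)
    free catalyst + added ligand ⇌ idle complex (K = 36.7 /M, k = 13.0 /M/min, Ea = 44.0 kJ/mol, ΔH = −25.0 kJ/mol)
    (constants at 70 °C)

At 12 min, green shows a quotient of 1.76 /M, and its neighbour with 1.0 M of reagent shows 1.75 /M, against the reckoned 1.71 /M. Teal shows 0.692 /M. The first chemist's region is long times: by 120 min teal shows 2.38 /M and holds 70.2% target, more than green's 48.7%. In green, with the concentrations as charged, substrate's forward half-life to target is 0.98 min, while target's forward half-life to isomer of the product, 180 min, is long against 12 min. Green holds 4.83% isomer of the product at 12.0 min and 31.5% at 120 min.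

The data are simulated with constants of no real substance, noise included.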